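**Plan**

1. Retrosynthesis: the 21 O–methyl bonds of a permethylated octamer are cut last. Before that, the four aryl ether bonds whose aryl carbon has two ortho hydrogens are cut (ring A O to ring B C1; ring C, E and G C6–O to ring D, F and H C1). This leaves 2,4,6-trimethoxyphenol, 5-iodo-1,2,3-trimethoxybenzene and three copies of one iodinated B–C type dimer.
2. Feature and key cut: rings C, E and G each carry oxygen on five contiguous carbons (C1, C6, C5, C4, C3) and one CH (C2). Cutting C3–C2 maps C3–C6 onto the four carbons of a squarate and C1–C2 onto a 1-aryloxyvinyl unit, so the crowded ring B O–C1 ether comes from an O-vinylation and not from a coupling.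
3. Forward: 2,6-dimethoxyphenol is O-vinylated, lithiated at the vinyl alpha carbon, added to dimethyl squarate and capped. Thermal ring expansion closes the pentaoxygenated ring; methylation and sterically controlled C–H borylation/iodination para to the ether oxygen give the dimer iodide.
4. The chain is joined from the ring A end: three rounds of copper-catalysed etherification with the dimer iodide and acetal removal give A–C, A–E and A–G. Ring H is added last and BBr3 frees the 21 hydroxyls.
5. Ring A and the iodine are introduced only after the organolithium step, because C–H bonds lying between two oxygens (rings A and B of an A–B vinyl ether) and an aryl halide would both compete with the vinyl C–H for the base.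
6. Stereochemistry: the target has no stereocentre. The one stereocentre on the way (C4 of the cyclobutenones, racemic) is erased when the ring becomes aromatic.

Key step: step 4

Remark: rings are lettered A to H from the 2,4,6-trihydroxyphenoxy end; in rings C, E and G, C1 bears the oxygen from ring B, D or F, C2 is the CH and C6 bears the oxygen to ring D, F or H; in rings B, D and F, C1 bears the oxygen from the preceding ring; MOM stands for methoxymethyl.

**Route**

Step 1
Reactants: 1 2,6-dimethoxyphenol
Product: 2 2-(ethenyloxy)-1,3-dimethoxybenzene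
Conditions: CaC2, KOH, DMSO, H2O (2 equiv), 130 °C, sealed tube
Reagents that add atoms: calcium carbide (source of acetylene), [Ca+2].[C-]#[C-]
Why: Base-mediated addition of the phenoxide to acetylene released from CaC2 (Reppe-type O-vinylation) should tolerate the two ortho methoxy groups because the electrophile is a small linear alkyne, and the aryl vinyl ether is stable to the basic medium.

Step 2
Reactants: 2 2-(ethenyloxy)-1,3-dimethoxybenzene; 3 dimethyl squarate
Product: 5 rac-4-[1-(2,6-dimethoxyphenoxy)ethenyl]-4-hydroxy-2,3-dimethoxycyclobut-2-en-1-one, via 1-(2,6-dimethoxyphenoxy)ethenyllithium 4 (not isolated)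
Conditions: t-BuLi (1.1 equiv), THF, −78 to −50 °C; then added to 3 in THF, −78 °C; aq. NH4Cl, −78 °C
Reagents that add atoms: none
Why: Alpha-lithiation of an enol ether followed by 1,2-addition of the vinyllithium to one carbonyl of the squarate (a vinylogous ester) is the standard entry to 4-alkenyl-4-hydroxycyclobutenones; lithium coordination by the vinyl and ortho-methoxy oxygens should direct the base to the vinyl alpha C–H, 2 has no ring C–H between two oxygens to compete, inverse addition at −78 °C limits double addition, and the new C4 stereocentre forms racemic and is erased in step 4.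

Step 3
Reactants: 5 rac-4-[1-(2,6-dimethoxyphenoxy)ethenyl]-4-hydroxy-2,3-dimethoxycyclobut-2-en-1-one
Product: 6 rac-4-[1-(2,6-dimethoxyphenoxy)ethenyl]-2,3-dimethoxy-4-(methoxymethoxy)cyclobut-2-en-1-one
Conditions: MOMCl, i-Pr2NEt, CH2Cl2, 0 °C to reflux
Reagents that add atoms: chloromethyl methyl ether, COCCl
Why: O-Alkylation of the tertiary alcohol by the reactive alpha-chloro ether under amine base (acetal protection) masks the future C6 oxygen with a group that should survive heat, base, borylation and copper catalysis and is later removed by mild acid beside methyl and aryl ethers.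

Step 4
Reactants: 6 rac-4-[1-(2,6-dimethoxyphenoxy)ethenyl]-2,3-dimethoxy-4-(methoxymethoxy)cyclobut-2-en-1-one
Product: 9 5-(2,6-dimethoxyphenoxy)-2,3-dimethoxy-4-(methoxymethoxy)phenol, via dienylketene 7 (not isolated), via cyclohexadienone 8 (not isolated)
Conditions: toluene (degassed, 0.02 M), 110 °C
Reagents that add atoms: none
Why: Heating should open the cyclobutenone by conrotatory 4-pi electrocyclic cleavage of the C1–C4 bond to the (Z)-dienylketene 7, and a disrotatory 6-pi electrocyclisation then joins the ketene carbon to the vinyl CH2, which is the C3–C2 bond of ring C, to give dienone 8, which tautomerises to phenol 9. The closest known reaction type is the thermal ring expansion of squarate-derived 4-alkenyl-4-alkoxycyclobutenones to hydroquinone monoethers (Moore rearrangement). The six-membered ring is closed by the 6-pi electrocyclisation and becomes aromatic, so no stereocentre is formed and the racemic C4 centre of 6 disappears. The step needs torquoselective opening with the C4 oxygen rotating outward and the vinyl group inward toward the ketene, which the donor character of the OMOM substituent secures. Regiochemistry follows from connectivity: the squarate carbons become C3 to C6 and the vinyl carbons C1 and C2, so the 2,6-dimethoxyphenoxy group sits on C1 next to the only CH. The two hydroquinone oxygens emerge differentiated, C3 as a free hydroxyl and C6 as the MOM ether.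

Step 5
Reactants: 9 5-(2,6-dimethoxyphenoxy)-2,3-dimethoxy-4-(methoxymethoxy)phenol
Product: 10 1-(2,6-dimethoxyphenoxy)-3,4,5-trimethoxy-2-(methoxymethoxy)benzene
Conditions: MeI, K2CO3, acetone, reflux
Reagents that add atoms: iodomethane, CI
Why: Williamson methylation of the only free phenol (the C3 hydroxyl delivered by the ketene carbon) fixes this oxygen as a methyl ether while the base-stable MOM group keeps the C6 oxygen distinct.

Step 6
Reactants: 10 1-(2,6-dimethoxyphenoxy)-3,4,5-trimethoxy-2-(methoxymethoxy)benzene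
Product: 11 2-{3,5-dimethoxy-4-[3,4,5-trimethoxy-2-(methoxymethoxy)phenoxy]phenyl}-4,4,5,5-tetramethyl-1,3,2-dioxaborolane
Conditions: [Ir(OMe)(cod)]2 (1.5 mol%), 4,4'-di-tert-butyl-2,2'-bipyridine (3 mol%), B2pin2 (1.0 equiv), THF, 80 °C
Reagents that add atoms: bis(pinacolato)diboron, CC1(C)OB(OC1(C)C)B1OC(C)(C)C(C)(C)O1
Why: Iridium-catalysed aromatic C–H borylation is governed by sterics, and in 10 the only aromatic C–H with no ortho substituent is the one para to the ether oxygen on the 2,6-dimethoxyphenoxy ring (the future C1 of ring B, D or F), the lone C–H of the pentaoxygenated ring being flanked by two oxygens.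

Step 7
Reactants: 11 2-{3,5-dimethoxy-4-[3,4,5-trimethoxy-2-(methoxymethoxy)phenoxy]phenyl}-4,4,5,5-tetramethyl-1,3,2-dioxaborolane
Product: 12 1-(4-iodo-2,6-dimethoxyphenoxy)-3,4,5-trimethoxy-2-(methoxymethoxy)benzene
Conditions: CuI (10 mol%), 1,10-phenanthroline (20 mol%), KI (1.5 equiv), MeOH/H2O 4:1, air, 80 °C
Reagents that add atoms: potassium iodide, [K+].[I-]
Why: Copper-catalysed aerobic iododeboronation (a Chan–Lam-type ipso-halogenation) replaces boron by iodine at the same carbon under neutral conditions, so neither electrophilic iodination of the electron-rich rings nor loss of the MOM acetal is expected.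

Step 8
Reactants: 13 2,4,6-trimethoxyphenol; 12 1-(4-iodo-2,6-dimethoxyphenoxy)-3,4,5-trimethoxy-2-(methoxymethoxy)benzene
Product: 14 1-[2,6-dimethoxy-4-(2,4,6-trimethoxyphenoxy)phenoxy]-3,4,5-trimethoxy-2-(methoxymethoxy)benzene (A–B–C trimer MOM ether)
Conditions: CuI (10 mol%), picolinic acid (20 mol%), K3PO4 (2 equiv), DMSO, 90 °C, argon
Reagents that add atoms: none
Why: Ullmann-type diaryl ether synthesis with a CuI/picolinic acid catalyst accepts di-ortho-substituted phenols, and here the hindrance lies only on the phenol because the iodide carbon of 12 has two ortho hydrogens; methyl ethers and the MOM acetal are stable to K3PO4.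

Step 9
Reactants: 14 A–B–C trimer MOM ether
Product: 15 6-[2,6-dimethoxy-4-(2,4,6-trimethoxyphenoxy)phenoxy]-2,3,4-trimethoxyphenol (A–B–C trimer phenol)
Conditions: HCl (1.25 M in MeOH), THF, 40 °C
Reagents that add atoms: none
Why: Acid-catalysed cleavage of the MOM acetal (transacetalisation to methanol) frees the ring C C6 hydroxyl while aryl methyl ethers and diaryl ethers are inert to dilute HCl.

Step 10
Reactants: 15 A–B–C trimer phenol; 12 1-(4-iodo-2,6-dimethoxyphenoxy)-3,4,5-trimethoxy-2-(methoxymethoxy)benzene
Product: 16 A–E pentamer MOM ether (15 O-arylated at ring C C6 by the 3,5-dimethoxy-4-[3,4,5-trimethoxy-2-(methoxymethoxy)phenoxy]phenyl group of 12)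
Conditions: CuI (20 mol%), picolinic acid (40 mol%), K3PO4 (2 equiv), DMSO, 90 °C, argon
Reagents that add atoms: none
Why: The Ullmann etherification of step 8 is repeated with the ring C C6 phenoxide, which is flanked by a methoxy and an aryloxy group but again meets an iodide carbon with two ortho hydrogens, and adds rings D and E in one operation.

Step 11
Reactants: 16 A–E pentamer MOM ether
Product: 17 A–E pentamer phenol (free ring E C6 hydroxyl, 13 methyl ethers)
Conditions: HCl (1.25 M in MeOH), THF, 40 °C
Reagents that add atoms: none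
Why: Acid-catalysed MOM cleavage as in step 9 frees the ring E C6 hydroxyl without touching the 13 methyl ethers or the four diaryl ether links.

Step 12
Reactants: 17 A–E pentamer phenol; 12 1-(4-iodo-2,6-dimethoxyphenoxy)-3,4,5-trimethoxy-2-(methoxymethoxy)benzene
Product: 18 A–G heptamer MOM ether (17 O-arylated at ring E C6 by the same aryl group; 18 methyl ethers, ring G C6 as MOM ether)
Conditions: CuI (20 mol%), picolinic acid (40 mol%), K3PO4 (2 equiv), DMSO, 90 °C, argon
Reagents that add atoms: none
Why: A third Ullmann etherification of the same kind adds rings F and G; the reacting centres are identical to those of step 10 and only the spectator chain is longer.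

Step 13
Reactants: 18 A–G heptamer MOM ether
Product: 19 A–G heptamer phenol (free ring G C6 hydroxyl, 18 methyl ethers)
Conditions: HCl (1.25 M in MeOH), THF, 40 °C
Reagents that add atoms: none
Why: Acid-catalysed MOM cleavage frees the ring G C6 hydroxyl, the last nucleophile needed, with all methyl and diaryl ethers inert to dilute HCl.

Step 14
Reactants: 19 A–G heptamer phenol; 20 5-iodo-1,2,3-trimethoxybenzene
Product: 21 henicosa-O-methyl ether of the target (19 O-arylated at ring G C6 by 3,4,5-trimethoxyphenyl)
Conditions: CuI (20 mol%), picolinic acid (40 mol%), K3PO4 (2 equiv), 20 (3 equiv), DMSO, 90 °C, argon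
Reagents that add atoms: none
Why: The same Ullmann etherification joins the ring G C6 phenoxide to the unhindered iodide carbon of 20, which can be used in excess, and completes the octameric skeleton with all 21 hydroxyls as methyl ethers.

Step 15
Reactants: 21 henicosa-O-methyl ether of the target
Product: 22 CNP0206369.0 (A–H octamer with 21 free hydroxyls)
Conditions: BBr3 (2 equiv per OMe), CH2Cl2, −78 °C to rt, argon; then H2O, 0 °C
Reagents that add atoms: none
Why: Lewis-acid demethylation with BBr3 proceeds by bromide attack on the methyl carbon of the boron-complexed ether, a path closed to the diaryl ether links, which have no sp3 carbon on oxygen, so the seven aryl–O–aryl bonds should survive while all 21 methyl groups are removed.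

**Compound list**

1 | 2,6-dimethoxyphenol | COc1cccc(OC)c1O | starting material
2 | 2-(ethenyloxy)-1,3-dimethoxybenzene | C=COc1c(OC)cccc1OC | intermediate
3 | dimethyl squarate (3,4-dimethoxycyclobut-3-ene-1,2-dione) | COC1=C(OC)C(=O)C1=O | starting material
4 | 1-(2,6-dimethoxyphenoxy)ethenyllithium | [Li]C(=C)Oc1c(OC)cccc1OC | intermediate
5 | rac-4-[1-(2,6-dimethoxyphenoxy)ethenyl]-4-hydroxy-2,3-dimethoxycyclobut-2-en-1-one | COC1=C(OC)C(O)(C(=C)Oc2c(OC)cccc2OC)C1=O | intermediate
6 | rac-4-[1-(2,6-dimethoxyphenoxy)ethenyl]-2,3-dimethoxy-4-(methoxymethoxy)cyclobut-2-en-1-one | COC1=C(OC)C(OCOC)(C(=C)Oc2c(OC)cccc2OC)C1=O | intermediate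
7 | (3Z)-5-(2,6-dimethoxyphenoxy)-2,3-dimethoxy-4-(methoxymethoxy)hexa-1,3,5-trien-1-one (dienylketene) | O=C=C(OC)/C(OC)=C(/OCOC)C(=C)Oc1c(OC)cccc1OC | intermediate
8 | 5-(2,6-dimethoxyphenoxy)-2,3-dimethoxy-4-(methoxymethoxy)cyclohexa-2,4-dien-1-one | O=C1CC(Oc2c(OC)cccc2OC)=C(OCOC)C(OC)=C1OC | intermediate
9 | 5-(2,6-dimethoxyphenoxy)-2,3-dimethoxy-4-(methoxymethoxy)phenol | Oc1cc(Oc2c(OC)cccc2OC)c(OCOC)c(OC)c1OC | intermediate
10 | 1-(2,6-dimethoxyphenoxy)-3,4,5-trimethoxy-2-(methoxymethoxy)benzene | COc1cc(Oc2c(OC)cccc2OC)c(OCOC)c(OC)c1OC | intermediate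
11 | 2-{3,5-dimethoxy-4-[3,4,5-trimethoxy-2-(methoxymethoxy)phenoxy]phenyl}-4,4,5,5-tetramethyl-1,3,2-dioxaborolane | COc1cc(Oc2c(OC)cc(B3OC(C)(C)C(C)(C)O3)cc2OC)c(OCOC)c(OC)c1OC | intermediate
12 | 1-(4-iodo-2,6-dimethoxyphenoxy)-3,4,5-trimethoxy-2-(methoxymethoxy)benzene | COc1cc(Oc2c(OC)cc(I)cc2OC)c(OCOC)c(OC)c1OC | intermediate
13 | 2,4,6-trimethoxyphenol | COc1cc(OC)c(O)c(OC)c1 | starting material
14 | 1-[2,6-dimethoxy-4-(2,4,6-trimethoxyphenoxy)phenoxy]-3,4,5-trimethoxy-2-(methoxymethoxy)benzene (A–B–C trimer MOM ether) | COc1cc(OC)c(Oc2cc(OC)c(Oc3cc(OC)c(OC)c(OC)c3OCOC)c(OC)c2)c(OC)c1 | intermediate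
15 | 6-[2,6-dimethoxy-4-(2,4,6-trimethoxyphenoxy)phenoxy]-2,3,4-trimethoxyphenol (A–B–C trimer phenol) | COc1cc(OC)c(Oc2cc(OC)c(Oc3cc(OC)c(OC)c(OC)c3O)c(OC)c2)c(OC)c1 | intermediate
16 | A–E pentamer MOM ether: 15 with the ring C C6 oxygen bearing the 3,5-dimethoxy-4-[3,4,5-trimethoxy-2-(methoxymethoxy)phenoxy]phenyl group | COc1cc(OC)c(Oc2cc(OC)c(Oc3cc(OC)c(OC)c(OC)c3Oc3cc(OC)c(Oc4cc(OC)c(OC)c(OC)c4OCOC)c(OC)c3)c(OC)c2)c(OC)c1 | intermediate
17 | A–E pentamer phenol: 16 with the MOM group replaced by hydrogen | COc1cc(OC)c(Oc2cc(OC)c(Oc3cc(OC)c(OC)c(OC)c3Oc3cc(OC)c(Oc4cc(OC)c(OC)c(OC)c4O)c(OC)c3)c(OC)c2)c(OC)c1 | intermediate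
18 | A–G heptamer MOM ether: 17 with the ring E C6 oxygen bearing the 3,5-dimethoxy-4-[3,4,5-trimethoxy-2-(methoxymethoxy)phenoxy]phenyl group | COc1cc(OC)c(Oc2cc(OC)c(Oc3cc(OC)c(OC)c(OC)c3Oc3cc(OC)c(Oc4cc(OC)c(OC)c(OC)c4Oc4cc(OC)c(Oc5cc(OC)c(OC)c(OC)c5OCOC)c(OC)c4)c(OC)c3)c(OC)c2)c(OC)c1 | intermediate
19 | A–G heptamer phenol: 18 with the MOM group replaced by hydrogen | COc1cc(OC)c(Oc2cc(OC)c(Oc3cc(OC)c(OC)c(OC)c3Oc3cc(OC)c(Oc4cc(OC)c(OC)c(OC)c4Oc4cc(OC)c(Oc5cc(OC)c(OC)c(OC)c5O)c(OC)c4)c(OC)c3)c(OC)c2)c(OC)c1 | intermediate
20 | 5-iodo-1,2,3-trimethoxybenzene | COc1cc(I)cc(OC)c1OC | starting material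
21 | henicosa-O-methyl ether of the target: 19 with the ring G C6 oxygen bearing 3,4,5-trimethoxyphenyl | COc1cc(OC)c(Oc2cc(OC)c(Oc3cc(OC)c(OC)c(OC)c3Oc3cc(OC)c(Oc4cc(OC)c(OC)c(OC)c4Oc4cc(OC)c(Oc5cc(OC)c(OC)c(OC)c5Oc5cc(OC)c(OC)c(OC)c5)c(OC)c4)c(OC)c3)c(OC)c2)c(OC)c1 | intermediate
22 | CNP0206369.0 (A–H octamer, 21 free hydroxyls, no stereocentre) | Oc1cc(O)c(Oc2cc(O)c(Oc3cc(O)c(O)c(O)c3Oc3cc(O)c(Oc4cc(O)c(O)c(O)c4Oc4cc(O)c(Oc5cc(O)c(O)c(O)c5Oc5cc(O)c(O)c(O)c5)c(O)c4)c(O)c3)c(O)c2)c(O)c1 | target

**Step count and risks**

Total steps: 15. Longest linear sequence: 15 steps (1 to 22); iodide 12 is made once in steps 1 to 7 and used in steps 8, 10 and 12.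

Steps most likely to fail:

Step 2. Deprotonation of the vinyl alpha C–H may be too slow at the temperature at which vinyllithium 4 survives. On warming, 4 may expel lithium 2,6-dimethoxyphenoxide by alpha-elimination, and surplus t-BuLi may add to 3. The fallback makes 4 by tin–lithium exchange instead of deprotonation. It sets out from 1 and returns at 5. Phenol 1 is O-alkenylated with trichloroethylene (KH, THF) to 2-{[(E)-1,2-dichloroethenyl]oxy}-1,3-dimethoxybenzene F1. Treatment with n-BuLi (2.2 equiv, THF, −78 to −40 °C) and then methanol should give the ynol ether 2-(ethynyloxy)-1,3-dimethoxybenzene F2. Palladium-catalysed hydrostannation (Bu3SnH, Pd(PPh3)4), which places tin on the oxygen-bearing carbon of ynol ethers, should give tributyl[1-(2,6-dimethoxyphenoxy)ethenyl]stannane F3. Exchange with n-BuLi in THF at −78 °C then generates 4 within minutes in the cold and free of t-BuLi, and addition to 3 as in step 2 rejoins the route at 5.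

Step 12. Bond formation at copper between the bulky phenoxide of 17 and 12 may be slow, so that hydrodeiodination of 12 and oxidative decay of the electron-rich phenoxide at 90 °C overtake the coupling. The fallback is an oxidative Chan–Evans–Lam coupling at room temperature, in which the aryl group is delivered by transmetalation from boron. It sets out from boronate 11 and phenol 17 and returns at 18. The pinacol ester of 11 is cleaved (NaIO4, NH4OAc, acetone/H2O, rt) to {3,5-dimethoxy-4-[3,4,5-trimethoxy-2-(methoxymethoxy)phenoxy]phenyl}boronic acid F4. This is coupled with 17 (Cu(OAc)2, pyridine, 4 Å molecular sieves, CH2Cl2, rt, dry air) to give 18; this coupling type accepts di-ortho-substituted phenols. The same exchange of partners would serve steps 8 and 10.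

Step 15. Some of the 21 methyl ethers may be cleaved incompletely, and the pyrogallol-type rings may be oxidised by air while the free polyphenol is isolated. The fallback isolates the product as its peracetate. It sets out from 21 and returns at 22. After the BBr3 treatment of step 15 the crude polyphenol is not purified but acetylated at once (Ac2O, pyridine, DMAP cat.) to the henicosaacetate of 22 F5. F5 should be stable to air and silica, so that under-demethylated material can be separated and resubmitted. Zemplén deacetylation (NaOMe cat., degassed MeOH, then acidic resin) then returns to 22.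

Further compounds
F1 | step 2 | 2-{[(E)-1,2-dichloroethenyl]oxy}-1,3-dimethoxybenzene | Cl/C(Oc1c(OC)cccc1OC)=C/Cl
F2 | step 2 | 2-(ethynyloxy)-1,3-dimethoxybenzene | C#COc1c(OC)cccc1OC
F3 | step 2 | tributyl[1-(2,6-dimethoxyphenoxy)ethenyl]stannane | CCCC[Sn](CCCC)(CCCC)C(=C)Oc1c(OC)cccc1OC
F4 | step 12 | {3,5-dimethoxy-4-[3,4,5-trimethoxy-2-(methoxymethoxy)phenoxy]phenyl}boronic acid | COc1cc(Oc2c(OC)cc(B(O)O)cc2OC)c(OCOC)c(OC)c1OC
F5 | step 15 | henicosaacetate of 22 | CC(=O)Oc1cc(OC(C)=O)c(Oc2cc(OC(C)=O)c(Oc3cc(OC(C)=O)c(OC(C)=O)c(OC(C)=O)c3Oc3cc(OC(C)=O)c(Oc4cc(OC(C)=O)c(OC(C)=O)c(OC(C)=O)c4Oc4cc(OC(C)=O)c(Oc5cc(OC(C)=O)c(OC(C)=O)c(OC(C)=O)c5Oc5cc(OC(C)=O)c(OC(C)=O)c(OC(C)=O)c5)c(OC(C)=O)c4)c(OC(C)=O)c3)c(OC(C)=O)c2)c(OC(C)=O)c1
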